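In the early minutes I watch the product c(partner)·c(free catalyst) in this flask: the first three equations below each run in proportion to it, so I count progress by its time integral.

left-handed substrate 0.090 M; partner 0.0990 M; free catalyst 0.90 mM; right-handed substrate 0.090 M

    partner + free catalyst + left-handed substrate → free catalyst + left-handed product (k1 = 416 /M²/min)
    partner + free catalyst + right-handed substrate → free catalyst + right-handed product (k2 = 41.6 /M²/min)
    partner + free catalyst → spent catalyst (k3 = 0.401 /M/min)
    free catalyst ⇌ dormant form (K4 = 0.496, k4 = 0.0164 /min)

- free catalyst is single-handed; left-handed substrate and right-handed substrate are mirror images of each other, charged as a racemate, each of them at the stated concentration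
- charge of left-handed substrate (flask): 0.090 M

* the form that holds most of the catalyst when 10% of the left-handed substrate and right-handed substrate together are converted (spent catalyst / free catalyst / dormant form)
* its share of the catalyst then
* apparent order in partner when 10% of the left-handed substrate and right-handed substrate together are converted (percent change of the rate of making left-handed product for one percent more partner charged)

The left-handed substrate reacts faster than the right-handed one, with a selectivity factor of 10.0, so the conversion asked for takes about 18.2% of the left-handed charge. That needs 4.82 × 10⁻⁴ M^2·min of the integral, which I call the exposure, and the partner charge doesn't enter it. Spent catalyst is this exposure times the constant of the third equation, so it reaches about 21.5% of the catalyst.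

Partner ends near 0.0810 M. Joining start and end through their means, I get a time of 6.67 min. Taking the equilibrium constant as dormant form over free catalyst, the two relax with a half-life of 14.0 min, both ways together. My time is shorter, so the dormant form lags that balance and holds about 7.32%. The largest holder is then free catalyst, with a share of 71.2%. At equal exposure, more partner raises the partner term and shortens the time, which leaves less dormant form, so I expect an order of 1.33.

The forecast gives free catalyst at 70%, lower than my share, and an order of 1.36, higher than mine, noting that “the dormant pool lags”.

The flask gives free catalyst at 70.1%, with spent catalyst at 21.3% and dormant form at 8.63%, after 7.11 min; the order is 1.3.

The spent catalyst read there returns an exposure of 4.78 × 10⁻⁴ M^2·min. The step that makes it holds the rate down at that conversion: without it the rate in this flask is 1.30 times the actual one. With twice the partner, the same exposure 4.82 × 10⁻⁴ M^2·min comes in at 0.476 of my time, and the simulated run with that charge gives a factor of 0.459.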